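The partner is the reagent you dose here, against a fixed charge of starting material, and you want the bis adduct standing after the hour.

| setting | teal | ochre | elm | alder | oak |
|---|---|---|---|---|---|
| starting material | 0.056 M | 0.056 M | 0.056 M | 0.056 M | 0.056 M |
| partner | 0.017 M | 0.10 M | 0.0280 M | 0.0448 M | 0.140 M |
| remark | run made earlier | run made earlier |  |  |  |
| time |  |  | 1.0 h | 1.0 h | 1.0 h |

- teal (time / min: bis adduct / %, single product / %): 4.00: 0, 11; 12.0: 0, 17; 20.0: 0, 20; 30.0: 1, 18; 50.0: 3, 20; 60.0: 1, 18
- ochre (time / min: bis adduct / %, single product / %): 4.00: 7, 36; 12.0: 14, 50; 20.0: 16, 53; 30.0: 19, 47; 50.0: 25, 45; 60.0: 29, 43

(scatter of a reading: 1.5 percentage points)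

- a reading or a percentage of single product counts all its forms, free or not

- bis adduct at the end, in percent of the starting material charged, for each flask in turn (elm, alder, oak)

I read teal first. Its readings stay level within their scatter from 20.0 min, yet late single product and bis adduct together, each bis adduct counted as one first addition, come to 0.692 of the partner charged, so I take about a third of the first additions to end in something unread. Ochre's two readings add up to a similar 72.0% of its starting material at 60.0 min, so I count one partner gone for each starting material there. Teal's first reading, with that share, gives a second-order constant of 3.65 L mol⁻¹ min⁻¹ for the first addition.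

Ochre's bis adduct jumps, then climbs in a line from 12.0 min to 60.0 min, with about 0.0320 M of partner left. The leak constant, the bis adduct made per minute for each unit of partner left (a pseudo-first-order constant, as if what the partner attacks stood at a fixed level), reads 0.00548 min⁻¹.

Turn the partner below the starting material, and the area under its curve in time is ln(c starting material / what remains of it) over the first addition's second-order constant and the partner's surplus deficit, so by hand the leak gives 1.86% for elm and 4.32% for alder, both without whatever jump those flasks have. Turn it above, and I let oak start from ochre's jump, read as 10.3%, as an assumption, while its surplus of partner leaks away, which makes 49.4% by my reckoning. Turn the time: the first addition's time at the charged starting material, 4.90 min, is shorter than the hour, but the leak's own 3.04 h is longer, so in oak I expect the bis adduct still to be climbing at the hour.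

The forecast says 3%, 7% and 41%, on the ground that “bis formation looks second order in free partner”.

The flasks give 2.47%, 5.61% and 48.4%.

    starting material + partner → single product (k = 2.20 L mol⁻¹ min⁻¹)
    starting material + partner → other mono adduct (k = 1.00 L mol⁻¹ min⁻¹)
    partner + single product → bis adduct (k = 5.60 L mol⁻¹ min⁻¹)
    partner + other mono adduct → bis adduct (k = 0.0610 L mol⁻¹ min⁻¹)
    crystals ⇌ single product, rate k5*(cs5 - [single product]) while solid is left; crystals form when [single product] > cs5 (solubility = 0.830 mM, k = 2.80 min⁻¹)

At the hour in oak, 25.6% of the 26.9% of single product stands as crystals. Put on oak's second half hour with the mean of its partner at the two ends, the leak constant gives 18 percentage points of bis adduct against 17 points found, and on alder's it gives 0.54 points against 0.44 points found.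

The numbers in the tables come from a simulation with made-up constants; scatter was added.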